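**Plan**

1. Locants follow 2,3-dihydro-1,4-benzodioxine: O1, C2 (aryl), C3 (methyl), O4, C4a, C5–C8 (allyl on C7), C8a. Retrosynthesis: the benzo ring (ring A) is taken back to a cyclohexenone by adding water and methanol and cutting C7–allyl; then O1–C8a is cut, opening the dioxane (ring B) to a p-quinone monoketal; the ketal goes back to a 4-alkoxyphenol; finally C2–aryl is cut (N-methoxy-N-methylamide plus aryl Grignard reagent).
2. Enabling feature: in ring A the allyl carbon C7 is para to C4a (which carries O4), and C8a (which carries O1) is ortho to C4a. This is the carbonyl / ketal carbon / enone β-carbon pattern of a 4,4-dialkoxycyclohexa-2,5-dienone, so O1 can reach C8a by conjugate addition and the carbonyl carbon can later take the allyl group.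
3. Forward order: side chain first (amide, aryl ketone, threo alcohol), then oxidative dearomatization of the phenol ring, then closure of ring B, then allyl addition and re-aromatization of ring A.
4. Stereochemistry: C3 is bought as the (R) centre of methyl (2R)-2-(4-hydroxyphenoxy)propanoate. C2 is set by Felkin–Anh reduction of the α-aryloxy ketone. Neither is touched afterwards.
5. Helpers: the ketal methoxy group and the dienone carbonyl oxygen leave as methanol and water in step 8, which also erases the transient ring-fusion centres.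

Key step: step 6

Remark on the chemistry: 1, 3 and 11 are taken as purchased. The transient centres C4a/C8a (in 10 and 12) and C7 (in 12 and 13) form as mixtures, are left undrawn in the SMILES, and disappear in step 8.

Step 1
Reactants: 1 methyl (2R)-2-(4-hydroxyphenoxy)propanoate
Product: 2 (2R)-2-(4-hydroxyphenoxy)-N-methoxy-N-methylpropanamide
Conditions: MeNH(OMe)·HCl (1.5 equiv), i-PrMgCl (4.2 equiv), THF, −20 to 0 °C; aq. NH4Cl
Reagents that add atoms: N,O-dimethylhydroxylamine hydrochloride (CNOC.Cl)
Why: Aminolysis of the ester by the magnesium amide gives the N-methoxy-N-methylamide, the phenol riding along as its magnesium phenoxide and the α-aryloxy centre staying (R) because it is not deprotonated at this temperature.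

Step 2
Reactants: 2 (2R)-2-(4-hydroxyphenoxy)-N-methoxy-N-methylpropanamide; 3 3,4,5-trimethoxyphenylmagnesium bromide
Product: 4 (2R)-2-(4-hydroxyphenoxy)-1-(3,4,5-trimethoxyphenyl)propan-1-one
Conditions: 3,4,5-(MeO)3C6H2MgBr (0.5 M in THF, 2.5 equiv), THF, −20 to 0 °C; cold aq. citric acid
Reagents that add atoms: none
Why: In this Weinreb ketone synthesis the aryl Grignard reagent adds once to form a stable magnesium chelate that releases the ketone only on acidic quench, one further equivalent being consumed by the phenol.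

Step 3
Reactants: 4 (2R)-2-(4-hydroxyphenoxy)-1-(3,4,5-trimethoxyphenyl)propan-1-one
Product: 5 4-{[(1R,2R)-1-hydroxy-1-(3,4,5-trimethoxyphenyl)propan-2-yl]oxy}phenol
Conditions: K[HB(sec-Bu)3] (1.0 M in THF, 2.3 equiv), THF, −78 °C; then H2O
Reagents that add atoms: none
Why: In this Felkin–Anh reduction the non-chelating potassium ion and the bulky hydride place the aryloxy group anti to the incoming hydride, which passes the α-hydrogen and should create the (1R) carbinol, that is the threo (1R,2R) pair.

Step 4
Reactants: 5 4-{[(1R,2R)-1-hydroxy-1-(3,4,5-trimethoxyphenyl)propan-2-yl]oxy}phenol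
Product: 7 4-{[(1R,2R)-1-[(tert-butyldimethylsilyl)oxy]-1-(3,4,5-trimethoxyphenyl)propan-2-yl]oxy}phenol, via bis-silyl ether 6 (not isolated)
Conditions: TBSCl (2.5 equiv), imidazole, DMAP (cat.), DMF, 40 °C; then MeOH, K2CO3 (3 equiv), rt
Reagents that add atoms: tert-butyldimethylsilyl chloride (CC(C)(C)[Si](C)(C)Cl)
Why: Exhaustive silylation followed by selective base-mediated methanolysis of the far more labile aryl silyl ether leaves only the benzylic oxygen masked, so that it cannot capture the oxidized ring in step 5 as a spiroketal.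

Step 5
Reactants: 7 4-{[(1R,2R)-1-[(tert-butyldimethylsilyl)oxy]-1-(3,4,5-trimethoxyphenyl)propan-2-yl]oxy}phenol
Product: 8 4-methoxy-4-{[(1R,2R)-1-[(tert-butyldimethylsilyl)oxy]-1-(3,4,5-trimethoxyphenyl)propan-2-yl]oxy}cyclohexa-2,5-dien-1-one
Conditions: PhI(OAc)2 (1.1 equiv), NaHCO3 (3 equiv), MeOH, 0 °C
Reagents that add atoms: methanol (CO)
Why: Oxidative dearomatization of a 4-alkoxyphenol by PhI(OAc)2 in methanol should give the mixed p-quinone monoketal, the non-phenolic trimethoxyphenyl ring being inert and NaHCO3 suppressing acid-catalysed ketal exchange, while the ketal carbon with its two identical vinyl arms is not yet a stereocentre.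

Step 6
Reactants: 8 4-methoxy-4-{[(1R,2R)-1-[(tert-butyldimethylsilyl)oxy]-1-(3,4,5-trimethoxyphenyl)propan-2-yl]oxy}cyclohexa-2,5-dien-1-one
Product: 10 (2R,3R)-4a-methoxy-3-methyl-2-(3,4,5-trimethoxyphenyl)-2,3,8,8a-tetrahydro-1,4-benzodioxin-7(4aH)-one (cis-fused; C4a/C8a unassigned), via free hydroxy dienone 9 (not isolated)
Conditions: Bu4NF (1.0 M in THF, 1.2 equiv), THF, 0 °C to rt
Reagents that add atoms: none
Why: Fluoride cleaves the benzylic silyl ether and the resulting tetrabutylammonium alkoxide of 9 adds to the β-carbon of one enone arm of the cross-conjugated dienone, the enolate then being protonated by the water carried by the reagent (intramolecular oxa-Michael addition). The closest known reaction types are the conjugate cyclization of 4-(2-hydroxyethoxy)cyclohexa-2,5-dienones to cis-fused 1,4-dioxanes and Michael additions to p-quinone monoketals. Ring B closes in the 6-exo-trig mode through a chair-like transition state. Of the two new stereocentres, the ring-fusion carbon C8a is forced cis to the ketal oxygen O4 by the three-atom tether, and the ketal carbon C4a becomes stereogenic through the choice between the two diastereotopic enone arms, which the equatorial aryl and methyl groups bias but need not control, because both centres are erased in step 8. The selectivity that matters is conjugate addition in preference to ketal exchange, which would give a spiroketal and make O1 and O4 interchangeable; it is secured by the acid-free basic medium, in which the ketal is inert, and by the tether, which cannot reach the carbonyl carbon. C2 and C3 take no part and keep their configuration.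

Step 7
Reactants: 10 (2R,3R)-4a-methoxy-3-methyl-2-(3,4,5-trimethoxyphenyl)-2,3,8,8a-tetrahydro-1,4-benzodioxin-7(4aH)-one; 11 allylmagnesium bromide
Product: 12 (2R,3R)-4a-methoxy-3-methyl-7-(prop-2-en-1-yl)-2-(3,4,5-trimethoxyphenyl)-2,3,4a,7,8,8a-hexahydro-1,4-benzodioxin-7-ol (C4a/C7/C8a unassigned)
Conditions: CH2=CHCH2MgBr (1.0 M in Et2O, 1.5 equiv), THF, −78 °C; aq. NH4Cl
Reagents that add atoms: none
Why: Grignard 1,2-addition of the allyl reagent to the enone carbonyl is much faster than enolization, so the β-alkoxy ketone should not undergo retro-Michael cleavage, and the configuration of the new carbinol centre is irrelevant.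

Step 8
Reactants: 12 (2R,3R)-4a-methoxy-3-methyl-7-(prop-2-en-1-yl)-2-(3,4,5-trimethoxyphenyl)-2,3,4a,7,8,8a-hexahydro-1,4-benzodioxin-7-ol
Product: 14 (2R,3R)-3-methyl-7-(prop-2-en-1-yl)-2-(3,4,5-trimethoxyphenyl)-2,3-dihydro-1,4-benzodioxine, via dienol ether carbinol 13 (not isolated)
Conditions: pyridinium p-toluenesulfonate (0.2 equiv), 4 Å molecular sieves, CH2Cl2, 0 °C to rt
Reagents that add atoms: none
Why: In this acid-catalysed dehydrative aromatization the allylic mixed ketal should ionize first and lose methanol to the sieves (cleavage of the ring C–O bond of the same ketal is reversible because the tethered hydroxyl recloses), proton loss from C8a then gives dienol ether 13, whose tertiary alcohol ionizes to an arenium ion that loses a C8 proton, and the mild acid leaves the benzylic C2–O1 bond and the terminal alkene untouched.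

**Compound list**

1 | methyl (2R)-2-(4-hydroxyphenoxy)propanoate | C[C@@H](Oc1ccc(O)cc1)C(=O)OC | starting material
2 | (2R)-2-(4-hydroxyphenoxy)-N-methoxy-N-methylpropanamide | C[C@@H](Oc1ccc(O)cc1)C(=O)N(C)OC | intermediate
3 | 3,4,5-trimethoxyphenylmagnesium bromide | COc1cc([Mg]Br)cc(OC)c1OC | starting material
4 | (2R)-2-(4-hydroxyphenoxy)-1-(3,4,5-trimethoxyphenyl)propan-1-one | C[C@@H](Oc1ccc(O)cc1)C(=O)c1cc(OC)c(OC)c(OC)c1 | intermediate
5 | 4-{[(1R,2R)-1-hydroxy-1-(3,4,5-trimethoxyphenyl)propan-2-yl]oxy}phenol | C[C@@H](Oc1ccc(O)cc1)[C@H](O)c1cc(OC)c(OC)c(OC)c1 | intermediate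
6 | tert-butyl{4-[(1R,2R)-1-[(tert-butyldimethylsilyl)oxy]-1-(3,4,5-trimethoxyphenyl)propan-2-yl]oxyphenoxy}dimethylsilane (bis-silyl ether, not isolated) | C[C@@H](Oc1ccc(O[Si](C)(C)C(C)(C)C)cc1)[C@H](O[Si](C)(C)C(C)(C)C)c1cc(OC)c(OC)c(OC)c1 | intermediate
7 | 4-{[(1R,2R)-1-[(tert-butyldimethylsilyl)oxy]-1-(3,4,5-trimethoxyphenyl)propan-2-yl]oxy}phenol | C[C@@H](Oc1ccc(O)cc1)[C@H](O[Si](C)(C)C(C)(C)C)c1cc(OC)c(OC)c(OC)c1 | intermediate
8 | 4-methoxy-4-{[(1R,2R)-1-[(tert-butyldimethylsilyl)oxy]-1-(3,4,5-trimethoxyphenyl)propan-2-yl]oxy}cyclohexa-2,5-dien-1-one | C[C@@H](OC1(OC)C=CC(=O)C=C1)[C@H](O[Si](C)(C)C(C)(C)C)c1cc(OC)c(OC)c(OC)c1 | intermediate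
9 | 4-{[(1R,2R)-1-hydroxy-1-(3,4,5-trimethoxyphenyl)propan-2-yl]oxy}-4-methoxycyclohexa-2,5-dien-1-one (formed as its alkoxide, not isolated) | C[C@@H](OC1(OC)C=CC(=O)C=C1)[C@H](O)c1cc(OC)c(OC)c(OC)c1 | intermediate
10 | (2R,3R)-4a-methoxy-3-methyl-2-(3,4,5-trimethoxyphenyl)-2,3,8,8a-tetrahydro-1,4-benzodioxin-7(4aH)-one, cis-fused, C4a/C8a unassigned | C[C@H]1OC2(OC)C=CC(=O)CC2O[C@@H]1c1cc(OC)c(OC)c(OC)c1 | intermediate
11 | allylmagnesium bromide | C=CC[Mg]Br | starting material
12 | (2R,3R)-4a-methoxy-3-methyl-7-(prop-2-en-1-yl)-2-(3,4,5-trimethoxyphenyl)-2,3,4a,7,8,8a-hexahydro-1,4-benzodioxin-7-ol, C4a/C7/C8a unassigned | C[C@H]1OC2(OC)C=CC(O)(CC=C)CC2O[C@@H]1c1cc(OC)c(OC)c(OC)c1 | intermediate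
13 | (2R,3R)-3-methyl-7-(prop-2-en-1-yl)-2-(3,4,5-trimethoxyphenyl)-2,3,7,8-tetrahydro-1,4-benzodioxin-7-ol, C7 unassigned (not isolated) | C[C@H]1OC2=C(CC(O)(CC=C)C=C2)O[C@@H]1c1cc(OC)c(OC)c(OC)c1 | intermediate
14 | (2R,3R)-3-methyl-7-(prop-2-en-1-yl)-2-(3,4,5-trimethoxyphenyl)-2,3-dihydro-1,4-benzodioxine | C=CCc1ccc2c(c1)O[C@H](c1cc(OC)c(OC)c(OC)c1)[C@@H](C)O2 | target

**Totals and risks**

Total steps: 8. Longest linear sequence: 8 steps (1 to 14).

Steps most likely to fail:

Step 8. Ionization of the tertiary carbinol may run ahead of methanol loss, so that the allyl group migrates or its double bond moves into conjugation. Alternatively, the ring C4a–O4 bond may ionize irreversibly once an arenium ion is possible, which would open ring B. The fallback sets out from 10 and returns at 14; it aromatizes the ketone before any allyl group is present. Pyridinium p-toluenesulfonate with 4 Å sieves in CH2Cl2 should expel methanol from 10 and tautomerize the dienone to the phenol (2R,3R)-3-methyl-2-(3,4,5-trimethoxyphenyl)-2,3-dihydro-1,4-benzodioxin-7-ol F1. Tf2O and pyridine in CH2Cl2 at 0 °C should convert it into the aryl triflate (2R,3R)-3-methyl-2-(3,4,5-trimethoxyphenyl)-2,3-dihydro-1,4-benzodioxin-7-yl trifluoromethanesulfonate F2. Stille coupling with allyltributylstannane (Pd(PPh3)4, LiCl, DMF, 90 °C) should then give 14. The allyl group thus arrives by cross-coupling on the finished arene instead of by carbonyl addition and dehydration.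

Step 6. After desilylation the base-sensitive dienone may degrade, or the conjugate addition may reverse during work-up, instead of the ring closing cleanly. The fallback sets out from Grignard reagent 3 and returns at 14; it abandons the dearomatization and closes the same aryl C–O bond on an aryl bromide.
- 4-Allylphenol is brominated ortho to the hydroxyl group (NBS, cat. i-Pr2NH, CH2Cl2, 0 °C) to give 2-bromo-4-(prop-2-en-1-yl)phenol F3.
- Mitsunobu reaction with ethyl (2S)-2-hydroxypropanoate (PPh3, DIAD, THF) inverts the lactate centre and should give ethyl (2R)-2-[2-bromo-4-(prop-2-en-1-yl)phenoxy]propanoate F4.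
- Aminolysis as in step 1 should give (2R)-2-[2-bromo-4-(prop-2-en-1-yl)phenoxy]-N-methoxy-N-methylpropanamide F5.
- Addition of 3 as in step 2 should give (2R)-2-[2-bromo-4-(prop-2-en-1-yl)phenoxy]-1-(3,4,5-trimethoxyphenyl)propan-1-one F6.
- Reduction as in step 3 should give (1R,2R)-2-[2-bromo-4-(prop-2-en-1-yl)phenoxy]-1-(3,4,5-trimethoxyphenyl)propan-1-ol F7.
- Intramolecular Buchwald–Hartwig etherification (Pd(OAc)2, 2-(di-tert-butylphosphino)-1,1'-binaphthyl, Cs2CO3, toluene, 70 °C) should close ring B with retention at both centres and give 14.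

Step 3. Facial selectivity may be poor if chelated hydride delivery competes with the Felkin–Anh mode, and the basic hydride may epimerize the α-aryloxy centre of 4. The fallback sets out from 4 and returns at 5. It uses catalyst-controlled Noyori–Ikariya asymmetric transfer hydrogenation with RuCl[(S,S)-TsDPEN](p-cymene) in HCO2H/Et3N (5:2) at room temperature. The sulfonyldiamine ligand, not the α-centre, then selects the carbonyl face, and the (S,S) catalyst should deliver the (1R) carbinol. No new compound arises.

**Further compounds**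

F1 | step 8 | (2R,3R)-3-methyl-2-(3,4,5-trimethoxyphenyl)-2,3-dihydro-1,4-benzodioxin-7-ol | C[C@H]1Oc2ccc(O)cc2O[C@@H]1c1cc(OC)c(OC)c(OC)c1
F2 | step 8 | (2R,3R)-3-methyl-2-(3,4,5-trimethoxyphenyl)-2,3-dihydro-1,4-benzodioxin-7-yl trifluoromethanesulfonate | C[C@H]1Oc2ccc(OS(=O)(=O)C(F)(F)F)cc2O[C@@H]1c1cc(OC)c(OC)c(OC)c1
F3 | step 6 | 2-bromo-4-(prop-2-en-1-yl)phenol | C=CCc1ccc(O)c(Br)c1
F4 | step 6 | ethyl (2R)-2-[2-bromo-4-(prop-2-en-1-yl)phenoxy]propanoate | C[C@@H](Oc1ccc(CC=C)cc1Br)C(=O)OCC
F5 | step 6 | (2R)-2-[2-bromo-4-(prop-2-en-1-yl)phenoxy]-N-methoxy-N-methylpropanamide | C[C@@H](Oc1ccc(CC=C)cc1Br)C(=O)N(C)OC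
F6 | step 6 | (2R)-2-[2-bromo-4-(prop-2-en-1-yl)phenoxy]-1-(3,4,5-trimethoxyphenyl)propan-1-one | C[C@@H](Oc1ccc(CC=C)cc1Br)C(=O)c1cc(OC)c(OC)c(OC)c1
F7 | step 6 | (1R,2R)-2-[2-bromo-4-(prop-2-en-1-yl)phenoxy]-1-(3,4,5-trimethoxyphenyl)propan-1-ol | C[C@@H](Oc1ccc(CC=C)cc1Br)[C@H](O)c1cc(OC)c(OC)c(OC)c1
F0 | step 3 | none | none
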